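Abbreviations: TBS = tert‑butyldimethylsilyl, PMB = 4‑methoxybenzyl, DIPT = diisopropyl tartrate. Ring numbering used throughout: C1 (ketone carbon), C2 (heptenyl‑bearing), C3 (hydroxymethyl‑bearing), C4 (carbinol), C5 (epoxide CH), C6 (quaternary epoxide carbon).

## Analysis of the target

The target is a cyclohex‑2‑enone fused to an oxirane (a 7‑oxabicyclo[4.1.0]hept‑3‑en‑2‑one) in which every ring carbon is substituted. C1 is the ketone, C2 carries an (E)‑hept‑1‑enyl group, C3 a CH2OH group, C4 a secondary hydroxyl, C5–C6 the epoxide, and C6 also the (E)‑3‑carboxybut‑2‑enyl chain. The three stereocentres C4, C5 and C6 are contiguous and all S; the C4 hydroxyl is cis to the epoxide oxygen and the C6 side chain is trans to both. The two side‑chain alkenes add two E geometries to be controlled. Sensitive points are the α,β‑epoxy ketone (base, nucleophiles), the allylic C4 carbinol next to the epoxide (acid, loss of water towards aromatic material), the 2‑alkenyl enone (conjugate addition) and the free acid, which tolerates neither hydride nor organometallic reagents. The difficulty is density: a tetrasubstituted C2=C3 alkene bearing a diene arm, a quaternary epoxide carbon and three oxygenated sp3 carbons, with no unfunctionalised ring position to work from. The plan rests on the unit C2=C3(CH2OH)–C4H(OH), which is a Morita–Baylis–Hillman adduct alkenylated at its β‑carbon. C2 and C3 can therefore be the two carbons of an alk‑2‑ynoate (the CH2OH arriving as the ester), C4 an aldehyde, and the heptenyl group a carbon nucleophile added in conjugate fashion. C5, C6 and C1 are then a three‑carbon tether with the stereochemistry of a 2,3‑epoxy alcohol.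

## Retrosynthetic reasoning

**Side chain.** Target 30 is the diol released from acetonide 29. The trisubstituted alkene of 29 is cut by cross‑metathesis into allyl compound 27 and methacrylic acid 28. The cut is made there because no acid or ester in the side chain would survive the hydride reductions and the organocopper step earlier on, whereas a bare allyl group passes through all of them. The forward reaction has to pick the terminal alkene over the two alkenes of the dienone and give the E isomer.

**Oxidation levels.** Dienone 27 goes back by functional‑group changes only: the C1 ketone to alcohol 26 and its silyl ether 25, the acetonide to diol 24, and the C3 hydroxymethyl group to the methyl ester of 23. C1 is held as a silyl ether and C3 as an ester because the ring‑forming step needs the ester as the only group that polarises the C2–C3 unit. The acetonide serves only to tell the three hydroxyls apart while C1 is oxidised.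

**Ring formation.** In 23 the bonds C2–heptenyl and C3–C4 are cut together, giving aldehyde–ynoate 16 and cuprate 21. No other pair of cuts removes the tetrasubstituted alkene, the ring and the diene arm at once, and both fragments are simple. Going forward, one operation forms the ring, two C–C bonds and the C4 stereocentre and joins the two branches. It has to add to C2 faster than to the aldehyde, let the first‑formed α‑metallated enoate turn over through allenoate 22, and close onto the correct aldehyde face.

**Cuprate.** Cuprate 21 comes from alkenyllithium 20, that from iodide 19, and 19 from heptyne 17 through alane 18. Hydroalumination fixes the E geometry at the start and each later metal exchange retains it.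

**Ynoate arm.** Aldehyde 16 is the oxidation product of alcohol 15, unmasked from bis‑silyl ether 14. In 14 (via carbinol 13) the C1–C2 bond is cut between the carbinol carbon and the alkyne, giving epoxy aldehyde 10 and methyl propiolate 11, used as acetylide 12. C1 must be the aldehyde first and C4 last, so the two ends have to be distinguishable from the outset.

**Stereochemistry.** Aldehyde 10 comes from epoxy alcohol 9, and the two C–O bonds of its epoxide are cut by a Sharpless epoxidation of Z allylic alcohol 8. This is the only point where absolute configuration enters: it sets C5 and C6, and C4 later follows from them. The cis relation of the two carbon arms on the epoxide, needed for both to lie in the ring, is inherited from the Z alkene.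

**Alkene.** Alcohol 8 is the reduction product of ester 7, whose C=C bond is cut by a Z‑selective olefination into phosphonate 4 (as its anion 6) and aldehyde 5; 4 comes from 1 and 2 via enolate 3. The olefination delivers C1 as an ester and C4 as a silyl ether, so the two ends are differentiated without a selective mono‑protection. A route through a diol with two primary allylic hydroxyls of similar reactivity would need exactly that.

## Alternatives that were turned down

**Alternative 1:** The C3–O and C6–O bonds are cut together, taking the epoxide oxygen and the C4 oxygen back to one molecule of dioxygen. Forward, photosensitised singlet oxygen would undergo [4+2] addition to cyclohexadiene A2 at C3 and C6, on the face away from the C1 silyl ether, giving endoperoxide A1. O–O cleavage would then hand both oxygens to one face, and base opening of the C3–C4 epoxide from a C1 ketone would reveal C2=C3 and the C4 hydroxyl.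
- For: the cis relation of the C4 hydroxyl and the epoxide oxygen follows from the mechanism. On relative configuration at C4–C6 this plan is stronger than the chosen one, which has to win C4 by chelation.
- Against: absolute configuration hangs on one allylic silyloxy centre steering the oxygen. A2 is a 1,3‑diene with a ring leaving group and can aromatise by loss of silanol, and it has several allylic C–H bonds open to the ene reaction. After A1 the heptenyl group is still missing, so C2 must be halogenated and cross‑coupled on a hindered enone, and the acetal must be turned into the enoic acid.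
- Comparison: at least eight linear operations follow the key step, against six here. The chosen plan offers instead a convergent step that closes the ring and attaches the heptenyl group together, with absolute configuration from a reagent‑controlled epoxidation.

**Alternative 2:** The C1–C6 bond is cut, C1 as an acyl‑anion equivalent and C6 as a ketone. Forward, a chiral triazolylidene would turn the aldehyde of acyclic keto‑aldehyde A4 into an acyl‑anion equivalent that adds to the allyl ketone, closing cyclohexanone A3 with its tertiary C6 alcohol.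
- For: intramolecular aldehyde–ketone benzoin closure to six‑membered α‑hydroxy ketones is established organocatalysis, so the key step is better precedented than the one chosen. C1 arrives as the ketone and C6 is made under catalyst control.
- Against: A4 must already carry C3, C4 and C5 as stereocentres, and C3 is destroyed later. Its allyl ketone can slip into conjugation and its α‑alkoxy centre can epimerise under the basic conditions. In A3 the epoxide does not yet exist (C5–O must be activated and displaced by the C6 oxygen with inversion), C2–C3 is saturated, and C2 has no heptenyl group.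
- Comparison: the route is longer on both sides of the key step. The chosen plan offers a ring closure that leaves C2, C3 and C4 at their final substitution, so only functional‑group adjustments remain.

**Alternative 3:** C1–C2 and C2–C3 are cut and C2 is removed as a one‑carbon unit, contracting the ring to a cyclopentanone. Forward, dibromocarbene would add to the enol double bond of silyl enol ether A6, and the adduct would open with loss of bromide and silicon to the ring‑expanded bromo‑enone A5.
- For: A5 has the ketone, the epoxide, the C4 oxygen and all three stereocentres in place, and a C2–Br bond suited to Stille or Suzuki alkenylation. For introducing the heptenyl group this is more reliable than a cuprate domino, and the endgame would be about as short.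
- Against: A6 is the enol ether of a ketone with a silyloxy leaving group β to the enolised carbon and an epoxide on the other α‑carbon, so making it invites β‑elimination. The carbene is generated with potassium tert‑butoxide, which is hostile to the epoxy ketone formed, and the allyl alkene is a second carbene acceptor. The cyclopentanone behind A6 needs its own enantioselective synthesis with the same three stereocentres.
- Comparison: the risk moves from the coupling to a base‑mediated step on a substrate set up to eliminate, and the route is linear. The chosen plan offers a short, reagent‑controlled entry to the stereocentres and a convergent ring formation.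

Key step: step 12

Assumption on the chemistry: the acetylide addition of step 6 is not expected to discriminate strongly between the faces of aldehyde 10. Compounds 13 to 26 are drawn as the C1 epimer whose oxygen is trans to the epoxide oxygen; the other epimer takes the same steps and both converge at ketone 27. If the epimers behave differently in step 12 they are separated after step 7.

## Route

Step 1
Reactants: 1 methyl 2-[bis(2,2,2-trifluoroethoxy)phosphoryl]acetate; 2 allyl bromide
Product: 4 methyl 2-[bis(2,2,2-trifluoroethoxy)phosphoryl]pent-4-enoate (racemic), via sodium phosphonoacetate enolate 3 (not isolated)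
Conditions: NaH, THF, 0 °C; then 2, 0 °C → rt
Reagents that add atoms: none
Why: C‑alkylation of a stabilised phosphonoacetate carbanion with an allylic bromide (SN2); one equivalent each of base and halide limits dialkylation, and the new centre is of no consequence because it becomes sp2 in step 2.

Step 2
Reactants: 4 methyl 2-[bis(2,2,2-trifluoroethoxy)phosphoryl]pent-4-enoate; 5 [(tert-butyldimethylsilyl)oxy]acetaldehyde
Product: 7 methyl (2Z)-2-allyl-4-[(tert-butyldimethylsilyl)oxy]but-2-enoate, via potassium phosphonate carbanion 6 (not isolated)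
Conditions: KN(SiMe3)2, 18-crown-6, THF, −78 °C; then 5
Reagents that add atoms: none
Why: Still–Gennari olefination: the electron‑poor phosphonate with a dissociated potassium counter‑ion eliminates faster than the adducts equilibrate, so the kinetic Z trisubstituted enoate should dominate. This places the ester carbon (future C1) and the silyloxymethyl carbon (future C4) cis and at different oxidation levels.

Step 3
Reactants: 7 methyl (2Z)-2-allyl-4-[(TBS)oxy]but-2-enoate
Product: 8 (2Z)-2-allyl-4-[(tert-butyldimethylsilyl)oxy]but-2-en-1-ol
Conditions: i-Bu2AlH, CH2Cl2, −78 °C; aq. potassium sodium tartrate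
Reagents that add atoms: none
Why: 1,2‑Reduction of an α,β‑unsaturated ester by i-Bu2AlH at low temperature gives the allylic alcohol without touching the silyl ether or the alkene geometry.

Step 4
Reactants: 8 (2Z)-2-allyl-4-[(TBS)oxy]but-2-en-1-ol
Product: 9 [(2R,3S)-2-allyl-3-({[tert-butyl(dimethyl)silyl]oxy}methyl)oxiran-2-yl]methanol
Conditions: Ti(OiPr)4 (cat.), D-(−)-DIPT (cat.), t-BuOOH, 4 Å MS, CH2Cl2, −20 °C
Reagents that add atoms: tert-butyl hydroperoxide, CC(C)(C)OO
Why: Sharpless asymmetric epoxidation: only the alkene allylic to the free hydroxyl is epoxidised, the terminal alkene being too remote for delivery. The D-(−)-tartrate gives the 2R,3S epoxide (the L-(+)-ester would give its enantiomer), which fixes C6 and C5 of the target; the cis relation of the two CH2O arms comes from the Z alkene.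

Step 5
Reactants: 9 [(2R,3S)-2-allyl-3-(TBSOCH2)oxiran-2-yl]methanol
Product: 10 (2S,3S)-2-allyl-3-({[tert-butyl(dimethyl)silyl]oxy}methyl)oxirane-2-carbaldehyde
Conditions: Dess–Martin periodinane, NaHCO3, CH2Cl2, 0 °C → rt
Reagents that add atoms: none
Why: Dess–Martin oxidation of a primary alcohol under buffered, non‑aqueous conditions; the α‑carbon is quaternary, so the epoxy aldehyde can neither enolise nor epimerise.

Step 6
Reactants: 10 (2S,3S)-2-allyl-3-(TBSOCH2)oxirane-2-carbaldehyde; 11 methyl propiolate
Product: 13 methyl (4S)-4-[(2R,3S)-2-allyl-3-({[tert-butyl(dimethyl)silyl]oxy}methyl)oxiran-2-yl]-4-hydroxybut-2-ynoate, via methyl 3-lithiopropiolate 12 (not isolated)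
Conditions: LiN(SiMe3)2, THF, −78 °C; then 10; AcOH, −78 °C
Reagents that add atoms: none
Why: 1,2‑Addition of a lithium acetylide to an aldehyde at −78 °C, where lithiated methyl propiolate is stable, forms the C1–C2 bond. The new carbinol centre C1 is expected as a mixture and is erased when C1 becomes the ketone.

Step 7
Reactants: 13 methyl (4S)-4-[(2R,3S)-2-allyl-3-(TBSOCH2)oxiran-2-yl]-4-hydroxybut-2-ynoate
Product: 14 methyl (4S)-4-[(2S,3S)-2-allyl-3-({[tert-butyl(dimethyl)silyl]oxy}methyl)oxiran-2-yl]-4-{[tert-butyl(dimethyl)silyl]oxy}but-2-ynoate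
Conditions: TBSOTf, 2,6-lutidine, CH2Cl2, −78 → 0 °C
Reagents that add atoms: tert-butyldimethylsilyl triflate, CC(C)(C)[Si](C)(C)OS(=O)(=O)C(F)(F)F
Why: Silylation of a hindered secondary propargylic alcohol with a silyl triflate and a hindered base; the chloride–imidazole method is avoided because nucleophilic amines add to ynoates.

Step 8
Reactants: 14 methyl (4S)-4-[(2S,3S)-2-allyl-3-(TBSOCH2)oxiran-2-yl]-4-[(TBS)oxy]but-2-ynoate
Product: 15 methyl (4S)-4-[(2S,3S)-2-allyl-3-(hydroxymethyl)oxiran-2-yl]-4-{[tert-butyl(dimethyl)silyl]oxy}but-2-ynoate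
Conditions: HF·pyridine, pyridine, THF, 0 °C
Reagents that add atoms: none
Why: Buffered fluoride desilylation distinguishes the unhindered primary silyl ether from the secondary one, which is flanked by a quaternary carbon and an alkyne; excess pyridine protects the epoxide.

Step 9
Reactants: 15 methyl (4S)-4-[(2S,3S)-2-allyl-3-(hydroxymethyl)oxiran-2-yl]-4-[(TBS)oxy]but-2-ynoate
Product: 16 methyl (4S)-4-[(2S,3R)-2-allyl-3-formyloxiran-2-yl]-4-{[tert-butyl(dimethyl)silyl]oxy}but-2-ynoate
Conditions: Dess–Martin periodinane, NaHCO3, CH2Cl2, 0 °C; used crude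
Reagents that add atoms: none
Why: Dess–Martin oxidation to the cis‑epoxy aldehyde; the product is taken on at once because 2,3‑epoxy aldehydes hydrate and degrade on silica.

Step 10
Reactants: 17 hept-1-yne
Product: 19 (1E)-1-iodohept-1-ene, via (E)-hept-1-enyl(diisobutyl)alane 18 (not isolated)
Conditions: i-Bu2AlH, hexane, 50 °C; then I2, THF, −50 °C → rt
Reagents that add atoms: iodine, II
Why: Syn hydroalumination of a terminal alkyne puts aluminium on the terminal carbon, and iodinolysis of the C–Al bond with retention gives the E alkenyl iodide (Zweifel hydroalumination–iodination).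

Step 11
Reactants: 19 (1E)-1-iodohept-1-ene
Product: 21 lithium di[(1E)-hept-1-en-1-yl]cuprate (solution, used directly), via (E)-hept-1-enyllithium 20 (not isolated)
Conditions: t-BuLi (2 equiv), Et2O, −78 °C; then CuI (0.5 equiv), −78 → −40 °C
Reagents that add atoms: CuI, [Cu]I; tert-butyllithium, [Li]C(C)(C)C
Why: Lithium–iodine exchange with two equivalents of t-BuLi (the second destroys t-BuI) retains the alkene geometry, and two alkenyllithiums with one CuI give the Gilman homocuprate.

Step 12
Reactants: 16 methyl (4S)-4-[(2S,3R)-2-allyl-3-formyloxiran-2-yl]-4-[(TBS)oxy]but-2-ynoate; 21 lithium di[(1E)-hept-1-en-1-yl]cuprate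
Product: 23 methyl (1S,4S,5S,6S)-6-allyl-1-[(tert-butyldimethylsilyl)oxy]-5,6-epoxy-2-[(1E)-hept-1-en-1-yl]-4-hydroxycyclohex-2-ene-3-carboxylate (ring numbering as defined above), via lithium allenoate 22 (not isolated)
Conditions: 21 (1.1 equiv) added to 16, Et2O–THF, −78 °C; MgBr2·OEt2, −78 → −20 °C; aq. NH4Cl
Reagents that add atoms: none
Why: Proposed new method: cuprate 21 π‑complexes the ynoate of 16 and transfers one heptenyl group syn to C2, which is the only alkyne carbon β to an electron‑withdrawing group as long as C1 is an ether; the α‑cuprio enoate formed has copper trans to the C1 tether and is inert to the aldehyde at −78 °C, but on warming it turns over through metal allenoate 22, in which the nucleophilic orbital at C3 is coplanar with the two substituents on C2. Attack from the C1 side on the tethered aldehyde is a 6‑(enolexo)‑exo‑trig aldol that forms C3–C4 and the six‑membered ring, and geometry allows only the endocyclic tetrasubstituted C2=C3 alkene. The closest known reaction types are cuprate additions to ω‑halo‑alk‑2‑ynoates in which the same intermediate is alkylated intramolecularly to a cycloalkene carboxylate, cuprate–ynoate–aldehyde three‑component couplings, and nickel‑ or palladium‑catalysed anti‑carbometalative cyclisations of alkynyl carbonyl compounds with boronic acids, which likewise need E/Z isomerisation of an alkenyl metal before closure. C4 is the one new stereocentre and is controlled by the C5–C6 epoxide: MgBr2 bridges the aldehyde and epoxide oxygens and holds the carbonyl oxygen on the epoxide face of the forming ring, so the hydroxyl ends cis to the epoxide oxygen, and the same rotamer keeps the metallated oxygen away from the C6 allyl group. The selectivity needed is conjugate addition ahead of 1,2‑addition to the aldehyde; it rests on the much higher rate of cuprate addition to ynoates, on the low carbonyl reactivity of an alkenyl ligand, on adding a near‑stoichiometric amount of 21 to 16 so that the reagent is never in excess, and on adding the Lewis acid only after the cuprate is consumed. The trisubstituted epoxide and the isolated allyl alkene are not attacked by organocopper species at these temperatures.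

Step 13
Reactants: 23 methyl (1S,4S,5S,6S)-6-allyl-1-[(TBS)oxy]-5,6-epoxy-2-[(1E)-hept-1-enyl]-4-hydroxycyclohex-2-ene-3-carboxylate
Product: 24 (1S,4S,5S,6S)-6-allyl-1-[(tert-butyldimethylsilyl)oxy]-5,6-epoxy-2-[(1E)-hept-1-en-1-yl]-3-(hydroxymethyl)cyclohex-2-en-4-ol
Conditions: i-Bu2AlH (excess), CH2Cl2, −78 °C; aq. potassium sodium tartrate
Reagents that add atoms: none
Why: i-Bu2AlH reduces the conjugated methyl ester to the primary allylic alcohol by 1,2‑hydride delivery; the first equivalent is consumed by the C4 hydroxyl, and at −78 °C the epoxide and silyl ether are left alone.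

Step 14
Reactants: 24 (1S,4S,5S,6S)-6-allyl-1-[(TBS)oxy]-5,6-epoxy-2-[(1E)-hept-1-enyl]-3-(hydroxymethyl)cyclohex-2-en-4-ol
Product: 25 isopropylidene acetal of 24 across the C3 hydroxymethyl oxygen and the C4 oxygen (1S,4S,5S,6S)
Conditions: 2,2-dimethoxypropane, pyridinium p-toluenesulfonate (cat.), CH2Cl2, rt
Reagents that add atoms: 2,2-dimethoxypropane, COC(C)(C)OC
Why: Acid‑catalysed transacetalisation: the C3 hydroxymethyl and C4 hydroxyl form a 1,3‑diol and close a six‑membered acetonide, leaving only the C1 oxygen to be unmasked.

Step 15
Reactants: 25 acetonide of 24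
Product: 26 (1S,4S,5S,6R)-6-allyl-5,6-epoxy-2-[(1E)-hept-1-en-1-yl]-3-(hydroxymethyl)cyclohex-2-ene-1,4-diol 3,4-acetonide (C1 hydroxyl free)
Conditions: Bu4NF, AcOH, THF, rt
Reagents that add atoms: none
Why: Fluoride cleavage of the secondary silyl ether; acetic acid keeps the liberated C1 oxygen protonated, which suppresses Payne migration of the neighbouring epoxide in the epimer whose C1 oxygen is anti to the C6–O bond.

Step 16
Reactants: 26 C1 alcohol acetonide
Product: 27 (4S,5S,6S)-6-allyl-5,6-epoxy-2-[(1E)-hept-1-en-1-yl]-4-hydroxy-3-(hydroxymethyl)cyclohex-2-en-1-one 3,4-acetonide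
Conditions: Dess–Martin periodinane, NaHCO3, CH2Cl2, 0 °C → rt
Reagents that add atoms: none
Why: Dess–Martin oxidation of the secondary allylic alcohol gives the 2‑alkenyl enone; C1 becomes sp2 so both C1 epimers converge, and C6 is quaternary so the epoxy ketone cannot epimerise.

Step 17
Reactants: 27 dienone acetonide; 28 methacrylic acid
Product: 29 (2E)-4-[(4S,5S,6S)-5,6-epoxy-2-[(1E)-hept-1-en-1-yl]-4-hydroxy-3-(hydroxymethyl)-1-oxocyclohex-2-en-6-yl]-2-methylbut-2-enoic acid 3,4-acetonide
Conditions: 28 (excess), second-generation Grubbs catalyst (H2IMes)(PCy3)Cl2Ru=CHPh (cat.), CH2Cl2, 40 °C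
Reagents that add atoms: none
Why: Olefin cross‑metathesis between a monosubstituted alkene and an excess of a 1,1‑disubstituted electron‑poor partner that does not homodimerise; the more stable E trisubstituted enoic acid is expected. The alkenes of the dienone are conjugated, hindered and electron‑poor and should not initiate.

Step 18
Reactants: 29 acid acetonide
Product: 30 (2E)-4-[(1S,5S,6S)-3-[(1E)-hept-1-en-1-yl]-5-hydroxy-4-(hydroxymethyl)-2-oxo-7-oxabicyclo[4.1.0]hept-3-en-1-yl]-2-methylbut-2-enoic acid (target)
Conditions: AcOH–H2O (4:1), 25 °C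
Reagents that add atoms: none
Why: Mild aqueous acid hydrolyses the isopropylidene acetal; the epoxide carbons are deactivated towards ionisation by the adjacent carbonyl (C6) and by the inductive effect of the C4 oxygen (C5).

## Compound list

1 | methyl 2-[bis(2,2,2-trifluoroethoxy)phosphoryl]acetate | COC(=O)CP(=O)(OCC(F)(F)F)OCC(F)(F)F | starting material
2 | allyl bromide (3-bromoprop-1-ene) | C=CCBr | starting material
3 | sodium enolate of 1 | COC(=O)[CH-]P(=O)(OCC(F)(F)F)OCC(F)(F)F.[Na+] | intermediate (not isolated)
4 | methyl 2-[bis(2,2,2-trifluoroethoxy)phosphoryl]pent-4-enoate (racemic) | COC(=O)C(CC=C)P(=O)(OCC(F)(F)F)OCC(F)(F)F | intermediate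
5 | [(tert-butyldimethylsilyl)oxy]acetaldehyde | O=CCO[Si](C)(C)C(C)(C)C | starting material
6 | potassium carbanion of 4 | COC(=O)[C-](CC=C)P(=O)(OCC(F)(F)F)OCC(F)(F)F.[K+] | intermediate (not isolated)
7 | methyl (2Z)-2-allyl-4-[(tert-butyldimethylsilyl)oxy]but-2-enoate | C=CC/C(=C/CO[Si](C)(C)C(C)(C)C)C(=O)OC | intermediate
8 | (2Z)-2-allyl-4-[(tert-butyldimethylsilyl)oxy]but-2-en-1-ol | C=CC/C(=C/CO[Si](C)(C)C(C)(C)C)CO | intermediate
9 | [(2R,3S)-2-allyl-3-({[tert-butyl(dimethyl)silyl]oxy}methyl)oxiran-2-yl]methanol | OC[C@@]1(CC=C)O[C@H]1CO[Si](C)(C)C(C)(C)C | intermediate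
10 | (2S,3S)-2-allyl-3-({[tert-butyl(dimethyl)silyl]oxy}methyl)oxirane-2-carbaldehyde | O=C[C@@]1(CC=C)O[C@H]1CO[Si](C)(C)C(C)(C)C | intermediate
11 | methyl propiolate | C#CC(=O)OC | starting material
12 | methyl 3-lithiopropiolate | [Li]C#CC(=O)OC | intermediate (not isolated)
13 | methyl (4S)-4-[(2R,3S)-2-allyl-3-({[tert-butyl(dimethyl)silyl]oxy}methyl)oxiran-2-yl]-4-hydroxybut-2-ynoate | COC(=O)C#C[C@H](O)[C@@]1(CC=C)O[C@H]1CO[Si](C)(C)C(C)(C)C | intermediate
14 | methyl (4S)-4-[(2S,3S)-2-allyl-3-({[tert-butyl(dimethyl)silyl]oxy}methyl)oxiran-2-yl]-4-{[tert-butyl(dimethyl)silyl]oxy}but-2-ynoate | COC(=O)C#C[C@H](O[Si](C)(C)C(C)(C)C)[C@@]1(CC=C)O[C@H]1CO[Si](C)(C)C(C)(C)C | intermediate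
15 | methyl (4S)-4-[(2S,3S)-2-allyl-3-(hydroxymethyl)oxiran-2-yl]-4-{[tert-butyl(dimethyl)silyl]oxy}but-2-ynoate | COC(=O)C#C[C@H](O[Si](C)(C)C(C)(C)C)[C@@]1(CC=C)O[C@H]1CO | intermediate
16 | methyl (4S)-4-[(2S,3R)-2-allyl-3-formyloxiran-2-yl]-4-{[tert-butyl(dimethyl)silyl]oxy}but-2-ynoate | COC(=O)C#C[C@H](O[Si](C)(C)C(C)(C)C)[C@@]1(CC=C)O[C@H]1C=O | intermediate
17 | hept-1-yne | CCCCCC#C | starting material
18 | [(1E)-hept-1-en-1-yl]bis(2-methylpropyl)alumane | CCCCC/C=C/[Al](CC(C)C)CC(C)C | intermediate (not isolated)
19 | (1E)-1-iodohept-1-ene | CCCCC/C=C/I | intermediate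
20 | (1E)-hept-1-en-1-yllithium | CCCCC/C=C/[Li] | intermediate (not isolated)
21 | lithium di[(1E)-hept-1-en-1-yl]cuprate | CCCCC/C=C/[Cu-]/C=C/CCCCC.[Li+] | intermediate
22 | lithium allenoate from 16 and 21 (heptenyl on C2, ester enolate at C3) | CCCCC/C=C/C(=C=C(OC)O[Li])[C@H](O[Si](C)(C)C(C)(C)C)[C@@]1(CC=C)O[C@H]1C=O | intermediate (not isolated)
23 | methyl (1S,4S,5S,6S)-6-allyl-1-[(tert-butyldimethylsilyl)oxy]-5,6-epoxy-2-[(1E)-hept-1-en-1-yl]-4-hydroxycyclohex-2-ene-3-carboxylate | CCCCC/C=C/C1=C(C(=O)OC)[C@H](O)[C@@H]2O[C@]2(CC=C)[C@H]1O[Si](C)(C)C(C)(C)C | intermediate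
24 | (1S,4S,5S,6S)-6-allyl-1-[(tert-butyldimethylsilyl)oxy]-5,6-epoxy-2-[(1E)-hept-1-en-1-yl]-3-(hydroxymethyl)cyclohex-2-en-4-ol | CCCCC/C=C/C1=C(CO)[C@H](O)[C@@H]2O[C@]2(CC=C)[C@H]1O[Si](C)(C)C(C)(C)C | intermediate
25 | 3,4-acetonide of 24 (1S,4S,5S,6S) | CCCCC/C=C/C1=C2COC(C)(C)O[C@@H]2[C@@H]3O[C@]3(CC=C)[C@H]1O[Si](C)(C)C(C)(C)C | intermediate
26 | (1S,4S,5S,6R)-6-allyl-5,6-epoxy-2-[(1E)-hept-1-en-1-yl]-3-(hydroxymethyl)cyclohex-2-ene-1,4-diol 3,4-acetonide | CCCCC/C=C/C1=C2COC(C)(C)O[C@@H]2[C@@H]3O[C@]3(CC=C)[C@H]1O | intermediate
27 | (4S,5S,6S)-6-allyl-5,6-epoxy-2-[(1E)-hept-1-en-1-yl]-4-hydroxy-3-(hydroxymethyl)cyclohex-2-en-1-one 3,4-acetonide | CCCCC/C=C/C1=C2COC(C)(C)O[C@@H]2[C@@H]3O[C@]3(CC=C)C1=O | intermediate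
28 | methacrylic acid | CC(=C)C(=O)O | starting material
29 | (2E)-2-methylbut-2-enoic acid bearing at C4 the ring of 27 in place of its allyl group (3,4-acetonide; 4S,5S,6S) | CCCCC/C=C/C1=C2COC(C)(C)O[C@@H]2[C@@H]3O[C@]3(C/C=C(\C)C(=O)O)C1=O | intermediate
30 | (2E)-4-[(1S,5S,6S)-3-[(1E)-hept-1-en-1-yl]-5-hydroxy-4-(hydroxymethyl)-2-oxo-7-oxabicyclo[4.1.0]hept-3-en-1-yl]-2-methylbut-2-enoic acid | CCCCC/C=C/C1=C(CO)[C@H](O)[C@@H]2O[C@]2(C/C=C(\C)C(=O)O)C1=O | target

## Step count and risk

Total step count: 18. Longest linear sequence: 16 steps (steps 1–9 and 12–18); the two‑step cuprate branch (steps 10–11) joins at step 12.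

**Step 12 (key step, new method).** Three things can go wrong.
- The alkenyl ligand may add to the aldehyde before conjugate addition is complete, since α,β‑epoxy aldehydes are activated electrophiles.
- The first‑formed syn α‑cuprio enoate may fail to turn over through the allenoate and simply be protonated to the acyclic dienoate on work‑up.
- Facial selectivity at C4 may be poor if THF and lithium salts out‑compete the magnesium chelate.

The fallback uses known chemistry and sets out from 16. Heating 16 with (E)-hept-1-enylboronic acid and Pd(PPh3)4 (zerovalent palladium) in methanol is an anti‑selective alkenylative cyclisation of an alkynal. The palladium‑bound alkyne attacks the aldehyde through its ester‑bearing carbon, the resulting alkenyl divalent palladium species transmetalates with the boronic acid, and reductive elimination places the heptenyl group on C2 trans to the new C3–C4 bond. This gives the same ring and comes back to the route at 23. With either closure, material of the wrong C4 configuration, methyl (1S,4R,5S,6S)-6-allyl-1-[(tert-butyldimethylsilyl)oxy]-5,6-epoxy-2-[(1E)-hept-1-en-1-yl]-4-hydroxycyclohex-2-ene-3-carboxylate F1, is recovered. It is oxidised with Dess–Martin periodinane to the C4 ketone methyl (1S,5R,6S)-6-allyl-1-[(tert-butyldimethylsilyl)oxy]-5,6-epoxy-2-[(1E)-hept-1-en-1-yl]-4-oxocyclohex-2-ene-3-carboxylate F2 and reduced with NaBH4 and CeCl3·7H2O. Hydride is expected on the face opposite the epoxide oxygen, which returns 23.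

**Step 17 (cross‑metathesis).** The likely problems are sluggish coupling of a 1,1‑disubstituted acid with an allyl group on a quaternary carbon, and competing metathesis at the heptenyl alkene that would truncate the diene arm. The fallback sets out from 27 and couples it with methacrolein, a more reactive partner that allows lower temperature and catalyst loading. This gives the (E)-enal (2E)-2-methyl-4-[ring of 27]but-2-enal 3,4-acetonide F3, which Pinnick oxidation (NaClO2, NaH2PO4, 2-methylbut-2-ene, t-BuOH–H2O) takes to 29.

**Step 4 (asymmetric epoxidation).** A Z, 2,3‑disubstituted allylic alcohol is the least favourable pattern for the titanium–tartrate catalyst, so turnover may be slow and enantioselectivity incomplete. The fallback moves the directing hydroxyl to the other end of the alkene, where the substrate is 3,3‑disubstituted, the most selective class. It sets out from 8 and runs as follows.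
- PMB trichloroacetimidate with catalytic La(OTf)3 gives (2Z)-2-allyl-4-[(tert-butyldimethylsilyl)oxy]but-2-en-1-yl 4-methoxybenzyl ether F4.
- Bu4NF frees the other hydroxyl to give (2Z)-3-{[(4-methoxybenzyl)oxy]methyl}hexa-2,5-dien-1-ol F5.
- Sharpless epoxidation, now with L-(+)-DIPT because the directing group has changed ends, gives {(2S,3R)-3-allyl-3-{[(4-methoxybenzyl)oxy]methyl}oxiran-2-yl}methanol F6.
- TBSCl and imidazole give its silyl ether F7.
- DDQ removes the PMB group and returns 9.

**Step 15 (C1 desilylation).** Cleavage may be slow at a silyl ether flanked by a quaternary carbon, and in the epimer drawn the epoxide can migrate (Payne rearrangement) once the C1 oxygen is free under basic fluoride. The fallback avoids basic fluoride. It sets out from 25, where aqueous HF in acetonitrile removes both the silyl ether and the acetonide to give the triol (1S,4S,5S,6R)-6-allyl-5,6-epoxy-2-[(1E)-hept-1-en-1-yl]-3-(hydroxymethyl)cyclohex-2-ene-1,4-diol F8. Re‑acetalisation with 2,2-dimethoxypropane and pyridinium p-toluenesulfonate again selects the 1,3‑diol (six‑membered acetal, against a seven‑membered one through the C1 hydroxyl) and returns 26.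

## Further compounds

F1 | step 12 | methyl (1S,4R,5S,6S)-6-allyl-1-[(tert-butyldimethylsilyl)oxy]-5,6-epoxy-2-[(1E)-hept-1-en-1-yl]-4-hydroxycyclohex-2-ene-3-carboxylate | CCCCC/C=C/C1=C(C(=O)OC)[C@@H](O)[C@@H]2O[C@]2(CC=C)[C@H]1O[Si](C)(C)C(C)(C)C
F2 | step 12 | methyl (1S,5R,6S)-6-allyl-1-[(tert-butyldimethylsilyl)oxy]-5,6-epoxy-2-[(1E)-hept-1-en-1-yl]-4-oxocyclohex-2-ene-3-carboxylate | CCCCC/C=C/C1=C(C(=O)OC)C(=O)[C@@H]2O[C@]2(CC=C)[C@H]1O[Si](C)(C)C(C)(C)C
F3 | step 17 | (2E)-2-methyl-4-[ring of 27]but-2-enal 3,4-acetonide | CCCCC/C=C/C1=C2COC(C)(C)O[C@@H]2[C@@H]3O[C@]3(C/C=C(\C)C=O)C1=O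
F4 | step 4 | (2Z)-2-allyl-4-[(tert-butyldimethylsilyl)oxy]but-2-en-1-yl 4-methoxybenzyl ether | C=CC/C(COCc1ccc(OC)cc1)=C/CO[Si](C)(C)C(C)(C)C
F5 | step 4 | (2Z)-3-{[(4-methoxybenzyl)oxy]methyl}hexa-2,5-dien-1-ol | C=CC/C(COCc1ccc(OC)cc1)=C/CO
F6 | step 4 | {(2S,3R)-3-allyl-3-{[(4-methoxybenzyl)oxy]methyl}oxiran-2-yl}methanol | COc1ccc(COC[C@@]2(CC=C)O[C@H]2CO)cc1
F7 | step 4 | tert-butyl({(2S,3R)-3-allyl-3-{[(4-methoxybenzyl)oxy]methyl}oxiran-2-yl}methoxy)dimethylsilane | COc1ccc(COC[C@@]2(CC=C)O[C@H]2CO[Si](C)(C)C(C)(C)C)cc1
F8 | step 15 | (1S,4S,5S,6R)-6-allyl-5,6-epoxy-2-[(1E)-hept-1-en-1-yl]-3-(hydroxymethyl)cyclohex-2-ene-1,4-diol | CCCCC/C=C/C1=C(CO)[C@H](O)[C@@H]2O[C@]2(CC=C)[C@H]1O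
A1 | alternative 1 | 1-(1,3-dioxolan-2-ylmethyl)-7-[(tert-butyldimethylsilyl)oxy]-4-{[(tert-butyldiphenylsilyl)oxy]methyl}-2,3-dioxabicyclo[2.2.2]oct-5-ene | C1[C@@]2(CO[Si](c3ccccc3)(c3ccccc3)C(C)(C)C)C=C[C@](CC3OCCO3)(OO2)[C@H]1O[Si](C)(C)C(C)(C)C
A2 | alternative 1 | tert-butyl({2-(1,3-dioxolan-2-ylmethyl)-4-{[(tert-butyldiphenylsilyl)oxy]methyl}cyclohexa-2,4-dien-1-yl}oxy)dimethylsilane | C1C(CO[Si](c2ccccc2)(c2ccccc2)C(C)(C)C)=CC=C(CC2OCCO2)[C@H]1O[Si](C)(C)C(C)(C)C
A3 | alternative 2 | 2-allyl-2-hydroxy-3-[(4-methoxybenzyl)oxy]-4-[(tert-butyldimethylsilyl)oxy]-5-{[(tert-butyldiphenylsilyl)oxy]methyl}cyclohexanone | C1[C@@H](CO[Si](c2ccccc2)(c2ccccc2)C(C)(C)C)[C@H](O[Si](C)(C)C(C)(C)C)[C@@H](OCc2ccc(OC)cc2)[C@@](O)(CC=C)C1=O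
A4 | alternative 2 | 4-[(tert-butyldimethylsilyl)oxy]-3-{[(tert-butyldiphenylsilyl)oxy]methyl}-5-[(4-methoxybenzyl)oxy]-6-oxonon-8-enal | O=CC[C@@H](CO[Si](c1ccccc1)(c1ccccc1)C(C)(C)C)[C@H](O[Si](C)(C)C(C)(C)C)[C@@H](OCc1ccc(OC)cc1)C(=O)CC=C
A5 | alternative 3 | 6-allyl-2-bromo-5,6-epoxy-4-[(tert-butyldimethylsilyl)oxy]-3-{[(tert-butyldiphenylsilyl)oxy]methyl}cyclohex-2-enone | BrC1=C(CO[Si](c3ccccc3)(c3ccccc3)C(C)(C)C)[C@H](O[Si](C)(C)C(C)(C)C)[C@@H]2O[C@]2(CC=C)C1=O
A6 | alternative 3 | trimethylsilyl enol ether of 2-allyl-2,3-epoxy-4-[(tert-butyldimethylsilyl)oxy]-5-{[(tert-butyldiphenylsilyl)oxy]methyl}cyclopentanone | C[Si](C)(C)OC1=C(CO[Si](c2ccccc2)(c2ccccc2)C(C)(C)C)[C@H](O[Si](C)(C)C(C)(C)C)[C@@H]2O[C@@]21CC=C
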